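**Plan**
1. Cuts, last bond first: the CH2–C bond to the filicinic acid ring, the aryl C3–CH2 bond, the O–prenyl bond, the two C–CH3 bonds at the CMe2 carbon, then the arene ring bond between C1 and an oxygen-bearing ortho carbon; the opened chain is cut at PhCO–CH2 and at CH2–CO2Me.
2. Enabling feature: in the benzoyl-bearing benzene ring, C1 carries the benzoyl group and C2, C4 and C6 carry oxygen, so every second ring carbon is oxygenated. That is a folded chain of one benzoate and three acetate units, methyl 3,5,7-trioxo-7-phenylheptanoate.
3. Forward: methyl benzoate, acetylacetone and CO2 give the chain (steps 1–3); the arene, the only ring made in the route, closes in step 4; silylation, prenylation, aminomethylation and desilylation follow (steps 5–8).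
4. The filicinic acid ring is not built; it comes from phloroisobutyrophenone by dearomatising gem-dimethylation (step 9). The two halves are joined last through the methylene carbon (step 10).
5. Stereochemistry: the target has no stereocentre and no stereogenic double bond. What must be controlled is regiochemistry, which comes from the twofold symmetry of 9 and 10 and from the single free hydroxyl of 12.

Key step: step 4

Remark 1 (assumption): since the target is achiral, "single enantiomer" is read as the single constitution in the enol tautomer drawn; 17 and 19 are written in that tautomer.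
Remark 2 (numbering): in the benzophenone ring C1 bears the benzoyl group; from step 6 on, C6 bears the prenyloxy group, C2 and C4 bear hydroxyl (or silyloxy at C4), and C3 is the carbon that receives the methylene group.

**Step 1**
Reactants: 1 acetylacetone; 2 methyl benzoate
Product: 4 1-phenylhexane-1,3,5-trione, via dilithium dianion of acetylacetone 3 (not isolated)
Conditions: 1 (2 equiv), LDA (4 equiv, commercial solution), THF, −78 → 0 °C; 2 (1 equiv), 0 °C → rt; 1 M HCl
Reagents that add atoms: none
Why: Claisen acylation of a 1,3-diketone dianion by a non-enolisable ester takes place at the terminal, last-formed carbanion, and the second equivalent of dianion deprotonates the product at once, which should stop a second acylation.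

**Step 2**
Reactants: 4 1-phenylhexane-1,3,5-trione
Product: 6 3,5,7-trioxo-7-phenylheptanoic acid, via trilithium trianion of the triketone 5 (not isolated)
Conditions: LDA (3.2 equiv), THF, 0 °C; CO2 (gas, excess), −78 → 0 °C; 1 M HCl, 0 °C, cold Et2O extraction, used at once
Reagents that add atoms: carbon dioxide, O=C=O
Why: the trianion of a 1,3,5-triketone reacts with electrophiles at its terminal CH2 carbanion, the least stabilised of the three sites, so carboxylation should place the acid at the methyl terminus, and cold acidification should keep the β-keto acid from losing CO2.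

**Step 3**
Reactants: 6 3,5,7-trioxo-7-phenylheptanoic acid
Product: 7 methyl 3,5,7-trioxo-7-phenylheptanoate
Conditions: CH2N2 (1.0 equiv, titrated ethereal solution), Et2O, −10 °C, 10 min; evaporation below 20 °C
Reagents that add atoms: diazomethane, C=[N+]=[N-]
Why: esterification with diazomethane is fast and neutral, so the acid should be methylated before it decarboxylates or cyclises, and with one equivalent the far less acidic enols should stay untouched.

**Step 4**
Reactants: 7 methyl 3,5,7-trioxo-7-phenylheptanoate
Product: 9 2,4,6-trihydroxybenzophenone, via 2-benzoylcyclohexane-1,3,5-trione 8 (not isolated)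
Conditions: Mg(OMe)2 (6 equiv, commercial solution in MeOH), MeOH, rt → 60 °C, Ar; then 1 M HCl, 0 °C
Reagents that add atoms: none
Why: Magnesium methoxide should convert 7 into a magnesium polyenolate in which the metal bridges the oxygens on C3, C5 and C7 of the chain, so that these three carbonyls are enolised and the ester carbonyl C1 is the only electrophile left. The carbon between the benzoyl and C5 carbonyls (chain C6, later ring C1) adds to C1, methoxide leaves, and trione 8 enolises to the aromatic ring of 9; the closest known reaction type is the base-mediated intramolecular Claisen condensation of 3,5,7-triketo esters to acylphloroglucinols. The six-membered ring closes in the 6-(enolendo)-exo-trig mode, the attacked C=O lying outside the new ring. No stereocentre is formed. The step needs C-acylation at chain C6 to win over aldol closure of C2 onto the benzoyl carbonyl (which would lead to a methyl 6-phenylresorcylate) and over O-acylation to a 4-hydroxy-6-phenacylpyran-2-one. The chelated 1,3,5-tricarbonyl unit secures this, since it removes the benzoyl carbonyl as an acceptor and holds C6 next to C1, while the methyl ester (unlike a carboxylate) stays electrophilic and any pyranone formed is reopened by methoxide.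

**Step 5**
Reactants: 9 2,4,6-trihydroxybenzophenone
Product: 10 2,6-dihydroxy-4-(triisopropylsilyloxy)benzophenone
Conditions: TIPSCl (1.05 equiv), imidazole (2.2 equiv), DMF, −20 → 0 °C
Reagents that add atoms: chlorotriisopropylsilane, CC(C)[Si](Cl)(C(C)C)C(C)C
Why: imidazole-promoted silylation with a bulky chlorosilane should take the 4-hydroxyl, which is the most acidic (para to the carbonyl) and the only one neither flanked nor hydrogen-bonded by the benzoyl group.

**Step 6**
Reactants: 10 2,6-dihydroxy-4-(triisopropylsilyloxy)benzophenone; 11 prenyl alcohol (3-methylbut-2-en-1-ol)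
Product: 12 2-hydroxy-6-(3-methylbut-2-enyloxy)-4-(triisopropylsilyloxy)benzophenone
Conditions: PPh3 (1.15 equiv), DIAD (1.15 equiv), THF, 0 °C → rt
Reagents that add atoms: none
Why: Mitsunobu etherification of a phenol with a primary allylic alcohol runs under neutral conditions that spare the aryl silyl ether, should give the unrearranged prenyl ether without C-alkylation, and should stop after one of the two equivalent ortho hydroxyls because the remaining one is locked in a strong hydrogen bond to the carbonyl.

**Step 7**
Reactants: 12 2-hydroxy-6-(3-methylbut-2-enyloxy)-4-(triisopropylsilyloxy)benzophenone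
Product: 13 3-(dimethylaminomethyl)-2-hydroxy-6-(3-methylbut-2-enyloxy)-4-(triisopropylsilyloxy)benzophenone
Conditions: Me2N+=CH2 I− (1.3 equiv), Et3N (1.3 equiv), MeCN, 0 → 40 °C
Reagents that add atoms: N,N-dimethylmethyleneiminium iodide (Eschenmoser's salt), C=[N+](C)C.[I-]
Why: a phenol Mannich reaction with a preformed iminium salt should take place ortho to the only free hydroxyl, at C3, because the other open position C5 is para to that hydroxyl and buried between the silyloxy group and the prenyloxy CH2.

**Step 8**
Reactants: 13 3-(dimethylaminomethyl)-2-hydroxy-6-(3-methylbut-2-enyloxy)-4-(triisopropylsilyloxy)benzophenone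
Product: 14 3-(dimethylaminomethyl)-2,4-dihydroxy-6-(3-methylbut-2-enyloxy)benzophenone
Conditions: TBAF (1.1 equiv), AcOH (1.2 equiv), THF, 0 °C; pH 7 buffer; crude product used directly
Reagents that add atoms: none
Why: fluoride cleaves an aryl silyl ether para to a carbonyl group readily at 0 °C, and the acetic acid buffer keeps the medium near neutral so that neither the prenyl ether nor the benzylic amine should be touched.

**Step 9**
Reactants: 15 phloroisobutyrophenone
Product: 17 isobutyrylfilicinic acid, via 3-methylphloroisobutyrophenone 16 (not isolated)
Conditions: NaOMe (4 equiv), MeI (2.5 equiv), MeOH, 0 °C → rt; 1 M HCl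
Reagents that add atoms: iodomethane, CI
Why: the polyphenoxide of an acylphloroglucinol is C-methylated by iodomethane, and the second methyl group enters the already methylated, more electron-rich carbon with loss of aromaticity, which is the standard dearomatising gem-dimethylation to acylfilicinic acids.

**Step 10**
Reactants: 14 3-(dimethylaminomethyl)-2,4-dihydroxy-6-(3-methylbut-2-enyloxy)benzophenone; 17 isobutyrylfilicinic acid
Product: 19 sarothralin, via benzophenone ortho-quinone methide 18 (not isolated)
Conditions: 14 (1.0 equiv), 17 (1.2 equiv), 1,4-dioxane, 90 °C, Ar; 5% aq. citric acid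
Reagents that add atoms: none
Why: the acidic trione 17 protonates the benzylic amine, dimethylamine is lost in a thermal Mannich-base elimination to ortho-quinone methide 18, and the enolate of 17 should add through its only unsubstituted ring carbon in a Michael reaction, after which tautomerisation restores the arene.

**Compound list**
1 | acetylacetone (pentane-2,4-dione) | CC(=O)CC(C)=O | starting material
2 | methyl benzoate | COC(=O)c1ccccc1 | starting material
3 | dilithium dianion of acetylacetone (formed in the flask) | [Li+].[Li+].C=C([O-])C=C(C)[O-] | intermediate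
4 | 1-phenylhexane-1,3,5-trione | CC(=O)CC(=O)CC(=O)c1ccccc1 | intermediate
5 | trilithium trianion of 1-phenylhexane-1,3,5-trione (formed in the flask) | [Li+].[Li+].[Li+].C=C([O-])C=C([O-])C=C([O-])c1ccccc1 | intermediate
6 | 3,5,7-trioxo-7-phenylheptanoic acid | OC(=O)CC(=O)CC(=O)CC(=O)c1ccccc1 | intermediate
7 | methyl 3,5,7-trioxo-7-phenylheptanoate | COC(=O)CC(=O)CC(=O)CC(=O)c1ccccc1 | intermediate
8 | 2-benzoylcyclohexane-1,3,5-trione (as magnesium enolate, formed in the flask) | O=C1CC(=O)C(C(=O)c2ccccc2)C(=O)C1 | intermediate
9 | 2,4,6-trihydroxybenzophenone, (2,4,6-trihydroxyphenyl)(phenyl)methanone | O=C(c1ccccc1)c1c(O)cc(O)cc1O | intermediate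
10 | 2,6-dihydroxy-4-(triisopropylsilyloxy)benzophenone | CC(C)[Si](Oc1cc(O)c(C(=O)c2ccccc2)c(O)c1)(C(C)C)C(C)C | intermediate
11 | prenyl alcohol (3-methylbut-2-en-1-ol) | CC(C)=CCO | starting material
12 | 2-hydroxy-6-(3-methylbut-2-enyloxy)-4-(triisopropylsilyloxy)benzophenone | CC(C)=CCOc1cc(O[Si](C(C)C)(C(C)C)C(C)C)cc(O)c1C(=O)c1ccccc1 | intermediate
13 | 3-(dimethylaminomethyl)-2-hydroxy-6-(3-methylbut-2-enyloxy)-4-(triisopropylsilyloxy)benzophenone | CN(C)Cc1c(O[Si](C(C)C)(C(C)C)C(C)C)cc(OCC=C(C)C)c(C(=O)c2ccccc2)c1O | intermediate
14 | 3-(dimethylaminomethyl)-2,4-dihydroxy-6-(3-methylbut-2-enyloxy)benzophenone | CN(C)Cc1c(O)cc(OCC=C(C)C)c(C(=O)c2ccccc2)c1O | intermediate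
15 | phloroisobutyrophenone, 2-methyl-1-(2,4,6-trihydroxyphenyl)propan-1-one | CC(C)C(=O)c1c(O)cc(O)cc1O | starting material
16 | 3-methylphloroisobutyrophenone, 2-methyl-1-(2,4,6-trihydroxy-3-methylphenyl)propan-1-one (formed in the flask) | CC(C)C(=O)c1c(O)cc(O)c(C)c1O | intermediate
17 | isobutyrylfilicinic acid, 3,5-dihydroxy-6,6-dimethyl-2-(2-methylpropanoyl)cyclohexa-2,4-dien-1-one | CC(C)C(=O)C1=C(O)C=C(O)C(C)(C)C1=O | intermediate
18 | ortho-quinone methide from 14, 5-benzoyl-4-hydroxy-2-(3-methylbut-2-enyloxy)-... 6-methylidenecyclohexa-2,4-dien-1-one skeleton (formed in the flask) | C=C1C(=O)C=C(OCC=C(C)C)C(C(=O)c2ccccc2)=C1O | intermediate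
19 | sarothralin, 4-{[3-benzoyl-2,6-dihydroxy-4-(3-methylbut-2-enyloxy)phenyl]methyl}-3,5-dihydroxy-6,6-dimethyl-2-(2-methylpropanoyl)cyclohexa-2,4-dien-1-one | CC(C)=CCOc1cc(O)c(CC2=C(O)C(C)(C)C(=O)C(C(=O)C(C)C)=C2O)c(O)c1C(=O)c1ccccc1 | target

**Totals**
Total step count: 10.
Longest linear sequence: 9 steps (steps 1–8 and 10); step 9 is a one-step branch.

**Three steps most likely to fail**

Step 7 (aminomethylation of 12). The iminium ion may be attacked slowly, because the only free hydroxyl is tied to the carbonyl by a hydrogen bond and the ring carries a bulky silyl ether. Attack para to that hydroxyl (at C5) or a second aminomethylation would erode the regiochemistry. The fallback sets out from 10 and comes back at 19; it introduces the one-carbon unit as a formyl group while the ring is still twofold symmetric. Vilsmeier–Haack formylation of 10 (POCl3, DMF, MeCN, 0 °C → rt; aq. NaOAc) can give only 3-benzoyl-2,4-dihydroxy-6-(triisopropylsilyloxy)benzaldehyde F1, since C3 and C5 of 10 are equivalent. Mitsunobu reaction of F1 with 11 (PPh3, DIAD, THF, 0 °C) should etherify the hydroxyl para to the formyl group, which is the more acidic one and is not wedged between two carbonyl groups, to give 3-benzoyl-2-hydroxy-4-(3-methylbut-2-enyloxy)-6-(triisopropylsilyloxy)benzaldehyde F2. Proline-catalysed Knoevenagel condensation of F2 with 17 in the presence of Hantzsch ester (CH2Cl2, rt) forms the arylmethylidene trione F3, which is reduced in the flask by hydride transfer to 4-O-triisopropylsilylsarothralin F4. TBAF/AcOH (THF, 0 °C) then gives 19. This replaces steps 6–8 and 10, runs at room temperature and needs no amine leaving group.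

Step 10 (union of 14 and 17). At 90 °C the methylene-bridged product can itself fragment by retro-Michael reaction to a quinone methide from either half, so the CH2 group may be redistributed to the two symmetrical dimers. Free dimethylamine promotes this, and the prenyl ether is exposed to a warm acidic partner. The fallback sets out from 12 and comes back at 19; it moves the electrophile to the filicinic half and runs the union cold in alkali. 12 is desilylated (TBAF/AcOH, THF, 0 °C) to 2,4-dihydroxy-6-(3-methylbut-2-enyloxy)benzophenone F5. F5, 17 and aqueous formaldehyde (1 equiv) are combined in 1% aqueous KOH at 0 °C. There 17 and formaldehyde give the methylidene trione 3-hydroxy-4,4-dimethyl-6-methylidene-2-(2-methylpropanoyl)cyclohex-2-ene-1,5-dione F6 in the flask, and the dianion of F5 should add to it through C3, the carbon between its two phenoxide oxygens (C5 is shielded by the prenyloxy CH2). Acidification with dilute citric acid gives 19. Under these equilibrating conditions the homodimer of 17 formed alongside is fed back through F6; this is the classical alkaline formaldehyde condensation of a phloroglucinol with an acylfilicinic acid, and any C5-linked isomer would have to be separated.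

Step 2 (carboxylation and handling of acid 6). The β-keto acid may lose CO2, or close to a resorcylic acid or a pyranone, while it is acidified, extracted and concentrated; in step 3 diazomethane may begin to methylate enols. The fallback sets out from 2 and comes back at 7; the free acid is never handled. Commercial 4-hydroxy-6-methylpyran-2-one F7 is converted with LDA (THF, −78 °C) into its dilithium dianion F8, which is acylated at the methyl-derived carbon by 2 to give 4-hydroxy-6-(2-oxo-2-phenylethyl)pyran-2-one F9, a stable enol lactone of acid 6. When F9 is placed in the magnesium methoxide/methanol of step 4, methoxide opens the lactone to the magnesium chelate of 7, and the route continues from 7 in the same flask to 9.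

**Further compounds**
F1 | step 7 | 3-benzoyl-2,4-dihydroxy-6-(triisopropylsilyloxy)benzaldehyde | O=Cc1c(O[Si](C(C)C)(C(C)C)C(C)C)cc(O)c(C(=O)c2ccccc2)c1O
F2 | step 7 | 3-benzoyl-2-hydroxy-4-(3-methylbut-2-enyloxy)-6-(triisopropylsilyloxy)benzaldehyde | O=Cc1c(O[Si](C(C)C)(C(C)C)C(C)C)cc(OCC=C(C)C)c(C(=O)c2ccccc2)c1O
F3 | step 7 | arylmethylidene trione, Knoevenagel adduct of F2 and 17 (either alkene geometry, not isolated) | CC(C)=CCOc1cc(O[Si](C(C)C)(C(C)C)C(C)C)c(C=C2C(=O)C(C)(C)C(O)=C(C(=O)C(C)C)C2=O)c(O)c1C(=O)c1ccccc1
F4 | step 7 | 4-O-triisopropylsilylsarothralin | CC(C)=CCOc1cc(O[Si](C(C)C)(C(C)C)C(C)C)c(CC2=C(O)C(C)(C)C(=O)C(C(=O)C(C)C)=C2O)c(O)c1C(=O)c1ccccc1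
F5 | step 10 | 2,4-dihydroxy-6-(3-methylbut-2-enyloxy)benzophenone | CC(C)=CCOc1cc(O)cc(O)c1C(=O)c1ccccc1
F6 | step 10 | 3-hydroxy-4,4-dimethyl-6-methylidene-2-(2-methylpropanoyl)cyclohex-2-ene-1,5-dione (not isolated) | C=C1C(=O)C(C)(C)C(O)=C(C(=O)C(C)C)C1=O
F7 | step 2 | 4-hydroxy-6-methylpyran-2-one | CC1=CC(O)=CC(=O)O1
F8 | step 2 | dilithium dianion of 4-hydroxy-6-methylpyran-2-one (not isolated) | [Li+].[Li+].C=C1C=C([O-])C=C([O-])O1
F9 | step 2 | 4-hydroxy-6-(2-oxo-2-phenylethyl)pyran-2-one | O=C(CC1=CC(O)=CC(=O)O1)c1ccccc1
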